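## Retrosynthetic overview

1. Both rings of the chromene are made in the last flask. The pyran O1–C2 bond comes from closure of an o-hydroxybenzylic allyl cation (protonated o-quinone methide) held as a contact ion pair by a chiral Brønsted acid; this sets C2.
2. The benzo ring comes from a Diels–Alder/aromatisation of a 4-substituted Chan-type 1,3-bis(silyloxy)diene (C7, C8, C8a, C4a) with 3-butyn-2-one (C5, C6, acetyl). The side chain on the diene terminus fixes the linear 6-acetyl-7-hydroxy pattern.
3. The diene comes from a vinylogous Mukaiyama aldol of Chan's diene with (E)-4-(feruloyloxy)-3-methylbut-2-enal. The ferulate is carried from the start, so there is no late esterification and no protecting-group step.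
4. The enal comes from Meyer–Schuster rearrangement of the ethynyl carbinol made from acetonyl ferulate (ferulic acid + chloroacetone).
5. Ring order: the guaiacyl ring is bought (ferulic acid); the benzo ring and then the pyran ring are formed in one operation at the end.

Assumption: the sense of induction of the chiral acid in step 6 cannot be derived from precedent; the (R)-catalyst is written, and its mirror image is used if it turns out to give the (2S)-chromene.

## Route

Step 1
Reactants: 1 (E)-ferulic acid; 2 chloroacetone
Product: 3 2-oxopropyl (2E)-3-(4-hydroxy-3-methoxyphenyl)prop-2-enoate (acetonyl ferulate)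
Conditions: KHCO3 (1.1 equiv), NaI (10 mol%), DMF, 23 °C
Reagents that add atoms: none
Why: Bicarbonate deprotonates only the carboxylic acid, not the phenol, and the carboxylate displaces chloride from the activated α-chloroketone (SN2 O-alkylation); no stereocentre is formed.

Step 2
Reactants: 3 acetonyl ferulate; 4 ethynylmagnesium bromide
Product: 5 rac-2-hydroxy-2-methylbut-3-yn-1-yl (E)-ferulate
Conditions: 4 (2.5 equiv), THF, −40 → 0 °C; then 1 M aq HCl, 0 °C
Reagents that add atoms: none
Why: After one equivalent has deprotonated the phenol, the acetylide Grignard reagent adds 1,2 to the ketone much faster than to the conjugated ester (Grignard addition); the tertiary carbinol is racemic, which does not matter because step 3 erases it.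

Step 3
Reactants: 5 rac-2-hydroxy-2-methylbut-3-yn-1-yl (E)-ferulate
Product: 6 (2E)-2-methyl-4-oxobut-2-en-1-yl (E)-ferulate
Conditions: MoO2(acac)2 (2 mol%), AuCl(PPh3) (2 mol%), AgOTf (2 mol%), toluene, 23 °C; E isomer separated from the minor Z isomer by chromatography
Reagents that add atoms: none
Why: Meyer–Schuster rearrangement: the molybdenum-oxo catalyst shifts the tertiary propargylic oxygen 1,3 through its molybdate ester to an allenol that tautomerises to the enal, so the carbinol centre disappears; the isomer with CHO trans to CH2O is the one carried on.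

Step 4
Reactants: 6 (2E)-2-methyl-4-oxobut-2-en-1-yl (E)-ferulate; 7 Chan's diene (1-methoxy-1,3-bis(trimethylsilyloxy)buta-1,3-diene)
Product: 9 methyl (6E)-5-hydroxy-8-{[(2E)-3-(4-hydroxy-3-methoxyphenyl)prop-2-enoyl]oxy}-7-methyl-3-oxooct-6-enoate, via bis-silyl aldol adduct 8 (not isolated)
Conditions: 7 (2.0 equiv), Ti(OiPr)4 (8 mol%), (±)-BINOL (8 mol%), THF, −78 → 23 °C; then 1 M aq HCl, THF, 0 °C
Reagents that add atoms: none
Why: Catalytic vinylogous Mukaiyama aldol: the terminal (γ) carbon of Chan's diene adds 1,2 to the enal carbonyl, and mild acid releases the δ-hydroxy-β-keto ester; the new secondary carbinol is made racemic on purpose because it is ionised away in step 6.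

Step 5
Reactants: 9 the δ-hydroxy-β-keto ester
Product: 11 tetrakis(trimethylsilyl) diene (4-substituted Chan-type 1-methoxy-1,3-bis(silyloxy)diene), via tris-silyl enol ether 10 (not isolated)
Conditions: Me3SiCl (3.5 equiv), Et3N, THF, 23 °C, filter under argon; then LiN(iPr)2 (1.1 equiv), Me3SiCl (in-situ quench), THF, −78 °C; non-aqueous work-up
Reagents that add atoms: chlorotrimethylsilane C[Si](C)(C)Cl
Why: Standard two-stage synthesis of a 1,3-bis(silyloxy)diene: O-silylation of phenol, carbinol and keto-ester enol, then kinetic γ-deprotonation of the β-silyloxy enoate and O-silylation of the dienolate (the in-situ quench keeps the amide base away from the cinnamate); no stereocentre is set.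

Step 6
Reactants: 11 tetrakis(trimethylsilyl) diene; 12 3-butyn-2-one
Product: 17 [(2R)-6-acetyl-7-hydroxy-2-methyl-2H-chromen-2-yl]methyl (2E)-3-(4-hydroxy-3-methoxyphenyl)prop-2-enoate (CNP0375196.1), via cyclohexadiene adduct 13 (not isolated), via silylated arene 14 (not isolated), via o-quinone methide ion pair 15 (not isolated), via bis-silyl chromene 16 (not isolated)
Conditions: 12 (1.5 equiv), toluene, 23 → 45 °C; then (R)-3,3′-bis(2,4,6-triisopropylphenyl)-1,1′-binaphthyl-2,2′-diyl N-triflylphosphoramide (10 mol%), −60 → −20 °C, dark; then 10% aq citric acid, THF, 0 °C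
Reagents that add atoms: none
Why: Proposed new method: the nucleophilic C4 terminus of the Chan-type diene bonds to the unsubstituted alkyne carbon of the ynone and the ketene-acetal carbon to the acetyl-bearing carbon (Diels–Alder reaction of a 1,1,3-trioxygenated diene with an alkynone), and loss of methanol gives the resacetophenone ring with the side chain locked para to the future 7-OH; the strong chiral acid then ionises the doubly activated benzylic silyl ether to an o-quinone-methide-type allyl cation paired with the chiral anion, and the ortho oxygen closes on the tertiary allyl terminus (cationic oxa-6π ring closure), creating the (R) quaternary centre under catalyst control; the closest known reaction types are the benzannulation/o-quinone methide/electrocyclisation cascade that builds both chromene rings in one step and the chiral N-triflylphosphoramide-catalysed intramolecular allylic substitution of o-hydroxyaryl allylic alcohols to 2,2-disubstituted 2H-chromenes.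

## Compound list

1 | (E)-ferulic acid | COc1cc(/C=C/C(=O)O)ccc1O | starting material
2 | chloroacetone | CC(=O)CCl | starting material
3 | 2-oxopropyl (E)-ferulate | CC(=O)COC(=O)/C=C/c1ccc(O)c(OC)c1 | intermediate
4 | ethynylmagnesium bromide | C#C[Mg]Br | starting material
5 | rac-2-hydroxy-2-methylbut-3-yn-1-yl (E)-ferulate (racemic tertiary carbinol) | C#CC(C)(O)COC(=O)/C=C/c1ccc(O)c(OC)c1 | intermediate
6 | (2E)-2-methyl-4-oxobut-2-en-1-yl (E)-ferulate | O=C/C=C(\C)COC(=O)/C=C/c1ccc(O)c(OC)c1 | intermediate
7 | Chan's diene, 1-methoxy-1,3-bis(trimethylsilyloxy)buta-1,3-diene (ketene acetal geometry not defined) | COC(O[Si](C)(C)C)=CC(=C)O[Si](C)(C)C | starting material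
8 | bis-silyl aldol adduct: methyl (6E)-8-(feruloyloxy)-7-methyl-3,5-bis(trimethylsilyloxy)octa-2,6-dienoate (racemic at C5, enol ether geometry not defined) | COC(=O)C=C(O[Si](C)(C)C)CC(O[Si](C)(C)C)/C=C(\C)COC(=O)/C=C/c1ccc(O)c(OC)c1 | intermediate (not isolated)
9 | methyl (6E)-8-(feruloyloxy)-5-hydroxy-7-methyl-3-oxooct-6-enoate (racemic at C5) | COC(=O)CC(=O)CC(O)/C=C(\C)COC(=O)/C=C/c1ccc(O)c(OC)c1 | intermediate
10 | tris-silyl enol ether: compound 8 with the ferulate phenol also O-silylated | COC(=O)C=C(O[Si](C)(C)C)CC(O[Si](C)(C)C)/C=C(\C)COC(=O)/C=C/c1ccc(O[Si](C)(C)C)c(OC)c1 | intermediate (not isolated)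
11 | tetrakis(trimethylsilyl) diene: (6E)-1-methoxy-7-methyl-1,3,5-tris(trimethylsilyloxy)octa-1,3,6-trien-8-yl (E)-3-[3-methoxy-4-(trimethylsilyloxy)phenyl]prop-2-enoate (racemic at C5, diene geometry not defined) | COC(O[Si](C)(C)C)=CC(O[Si](C)(C)C)=CC(O[Si](C)(C)C)/C=C(\C)COC(=O)/C=C/c1ccc(O[Si](C)(C)C)c(OC)c1 | intermediate
12 | 3-butyn-2-one | CC(=O)C#C | starting material
13 | cyclohexadiene adduct: 1-acetyl-6-methoxy-4,6-bis(trimethylsilyloxy)cyclohexa-1,4-diene carrying the silylated side chain at C3 (diastereomer mixture) | COC1(O[Si](C)(C)C)C=C(O[Si](C)(C)C)C(C(O[Si](C)(C)C)/C=C(\C)COC(=O)/C=C/c2ccc(O[Si](C)(C)C)c(OC)c2)C=C1C(C)=O | intermediate (not isolated)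
14 | silylated arene: (2E)-4-[5-acetyl-2,4-bis(trimethylsilyloxy)phenyl]-2-methyl-4-(trimethylsilyloxy)but-2-en-1-yl O-trimethylsilyl-(E)-ferulate (racemic) | CC(=O)c1cc(C(O[Si](C)(C)C)/C=C(\C)COC(=O)/C=C/c2ccc(O[Si](C)(C)C)c(OC)c2)c(O[Si](C)(C)C)cc1O[Si](C)(C)C | intermediate (not isolated)
15 | o-quinone methide (exocyclic alkene Z), present as its O-protonated contact ion pair with the phosphoramide anion; neutral form drawn | CC(=O)C1=C/C(=C/C=C(\C)COC(=O)/C=C/c2ccc(O[Si](C)(C)C)c(OC)c2)C(=O)C=C1O[Si](C)(C)C | intermediate (not isolated)
16 | bis-silyl chromene: (2R)-chromene with 7-O-SiMe3 and ferulate 4-O-SiMe3 | COc1cc(/C=C/C(=O)OC[C@@]2(C)C=Cc3cc(C(C)=O)c(O[Si](C)(C)C)cc3O2)ccc1O[Si](C)(C)C | intermediate (not isolated)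
17 | [(2R)-6-acetyl-7-hydroxy-2-methyl-2H-chromen-2-yl]methyl (2E)-3-(4-hydroxy-3-methoxyphenyl)prop-2-enoate | COc1cc(/C=C/C(=O)OC[C@@]2(C)C=Cc3cc(C(C)=O)c(O)cc3O2)ccc1O | target

## Step count and risks

Total step count: 6. Longest linear sequence: 6 (1 → 3 → 5 → 6 → 9 → 11 → 17).

Steps most likely to fail:

Step 6 (key step). The cycloaddition of a diene with a branched C4 substituent may be slow. Traces of amine or achiral acid carried over from step 5 can switch off the chiral acid or open a racemic background closure. The catalyst has to distinguish CH3 from CH2O-acyl at a cationic terminus, which is not precedented. Fallback: setting out from 11, the same Diels–Alder reaction with 12 is run and the ring closure is triggered with an achiral acid (diphenyl phosphate, 5 mol%, toluene, 0 °C), followed by the same citric acid work-up. This gives the racemate, that is 17 together with its mirror image [(2S)-6-acetyl-7-hydroxy-2-methyl-2H-chromen-2-yl]methyl (E)-ferulate F2. The enantiomers are separated by preparative supercritical-fluid chromatography on an amylose tris(3,5-dimethylphenylcarbamate) phase; F2 may be recyclable by heating in toluene (ring opening to the o-quinone methide and reclosure), though this is untested. The fallback comes back to the route at 17.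

Step 5. The lithium amide may attack the cinnamate, or the γ-anion may eliminate the allylic silyloxy group. Fallback: setting out from 6, the Mukaiyama adduct 8 is not hydrolysed to 9. It is treated in the same flask with Et3N (4 equiv) and Me3SiOTf (2.2 equiv) in CH2Cl2/Et2O at 0 °C, which silylates the phenol and the γ-position by soft enolisation. No hydroxy keto ester is isolated, no lithium amide is used, and no new compound is made (F0). The fallback comes back to the route at 11.

Step 3. The tertiary ethynyl carbinol may follow the Rupe pathway to an enone, be hydrated by gold, or be captured by the neighbouring ester carbonyl. Fallback: setting out from 3, the two-carbon aldehyde unit is added by olefination instead of ethynylation/rearrangement. Wittig reaction with (1,3-dioxolan-2-ylmethyl)triphenylphosphonium bromide and KOtBu (2.1 equiv, THF, 0 → 23 °C) gives (2E)-3-(1,3-dioxolan-2-yl)-2-methylprop-2-en-1-yl (E)-ferulate F1 (E/Z mixture, E drawn). Hydrolysis with 1 M aq HCl in THF at 23 °C releases the enal, and the E isomer is separated as in step 3. The fallback comes back to the route at 6.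

Further compounds
F1 | step 3 | (2E)-3-(1,3-dioxolan-2-yl)-2-methylprop-2-en-1-yl (2E)-3-(4-hydroxy-3-methoxyphenyl)prop-2-enoate | COc1cc(/C=C/C(=O)OC/C(C)=C/C2OCCO2)ccc1O
F0 | step 5 | none | none
F2 | step 6 | [(2S)-6-acetyl-7-hydroxy-2-methyl-2H-chromen-2-yl]methyl (2E)-3-(4-hydroxy-3-methoxyphenyl)prop-2-enoate | COc1cc(/C=C/C(=O)OC[C@]2(C)C=Cc3cc(C(C)=O)c(O)cc3O2)ccc1O
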